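**Assumption (atom labels used throughout):** ring A = C1–C5 (C2 bears OAc, C4 bears Me and OH), cyclobutane = C1, C5, C6, C10, ring C = C6–C10 (C8 bears the tiglate, C10 the methyl), lactone = O–C12(=O)–C11(C13H2OAc)=C7; "exo" means the face of a five-membered ring turned away from the cyclobutane.

## Retrosynthetic overview

1. Target ⇐ C4 silyl ether ⇐ intramolecular Wittig closure of the butenolide (C7=C11) from a C6–O bromoacetate carrying the C8 tiglate.
2. The C8–O and C6–O bonds come from two silyl enol ether oxygenations. The C6–O bond formation on a bridgehead enol ether is the key step: it creates the quaternary carbinol and locks the cis-syn-cis 5-4-5 core.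
3. That enol ether comes from methyl cuprate addition to a transient cyclobutene-fused enone (C6=C10), made by E1cB from a photoadduct. Both ring-fusion carbons become planar, so the ring-fusion stereochemistry of the photoadduct no longer matters.
4. The cyclobutane comes from a [2+2] photocycloaddition of 3-acetoxycyclopentenone (ring C) with an enantiopure ring A cyclopentene, made in two steps from the enzymatically derived cis-monoacetate.
5. Ring order: ring A (chiral pool) and ring C (dione) → cyclobutane → butenolide last.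

## Route

**Step 1**
Reactants: 1 cyclopentane-1,3-dione
Product: 2 3-oxocyclopent-1-en-1-yl acetate
Conditions: AcCl, pyridine, CH2Cl2, 0 °C
Reagents that add atoms: acetyl chloride, CC(Cl)=O
Why: O-acylation of the dione enol gives the enol acetate, the usual chromophore for de Mayo-type photocycloadditions, and its acetate later serves as the leaving group.

**Step 2**
Reactants: 3 (1R,4S)-cis-4-acetoxycyclopent-2-en-1-ol
Product: 4 (4S)-4-acetoxycyclopent-2-en-1-one
Conditions: MnO2, CH2Cl2, rt
Reagents that add atoms: none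
Why: Allylic alcohol oxidation with MnO2 is neutral, so the β-acetoxy enone does not eliminate and the acetoxy-bearing stereocentre (later C2) is untouched.

**Step 3**
Reactants: 4 (4S)-4-acetoxycyclopent-2-en-1-one
Product: 6 (1S,4R)-4-methyl-4-(triethylsilyloxy)cyclopent-2-en-1-yl acetate, via magnesium alkoxide 5 (not isolated)
Conditions: MeMgBr, LaCl3·2LiCl, THF, −78 °C; then TESOTf, −78 → 0 °C
Reagents that add atoms: methylmagnesium bromide, C[Mg]Br; triethylsilyl triflate, CC[Si](CC)(CC)OS(=O)(=O)C(F)(F)F
Why: Lanthanum-promoted Grignard 1,2-addition at −78 °C is fast and non-basic (ketone before acetate, no E1cB), methyl enters anti to the acetoxy group so the two oxygens end up cis (sets C4), and the alkoxide is silylated in situ.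

**Step 4**
Reactants: 2 3-oxocyclopent-1-en-1-yl acetate; 6 (1S,4R)-4-methyl-4-(triethylsilyloxy)cyclopent-2-en-1-yl acetate
Product: 7 tricyclic β-acetoxy ketone (C7=O; C10-OAc; C6-H; cis-anti-cis isomer drawn; the C6/C10-epimeric cis-syn-cis isomer is also present)
Conditions: hν (350 nm), CH2Cl2, −20 °C
Reagents that add atoms: none
Why: In this de Mayo-type enone–alkene [2+2] photocycloaddition the enone adds to the alkene face opposite both ring A oxygens (sets C1 and C5, cis-fused), the fully substituted acetoxy-bearing carbon C10 bonds to C1 (the alkene carbon remote from the quaternary C4) while the CH terminus C6 bonds to C5, and the ring-fusion mixture is irrelevant because step 5 flattens C6 and C10.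

**Step 5**
Reactants: 7 tricyclic β-acetoxy ketone
Product: 10 cis-syn-cis α-silyloxy ketone (C6-OTMS; C10-Me; C7=O), via strained enone 8 (not isolated), via bridgehead silyl enol ether 9 (not isolated)
Conditions: DBU, THF, −40 → 0 °C; then Me2CuLi, TMSCl, THF, −78 °C; then DMDO, acetone/CH2Cl2, −40 °C
Reagents that add atoms: lithium dimethylcuprate, [Li+].C[Cu-]C; chlorotrimethylsilane, C[Si](C)(C)Cl; dimethyldioxirane, CC1(C)OO1
Why: Proposed new method: DBU induces E1cB loss of acetate to the transient cyclobutene-fused cyclopentenone 8, in which C6 and C10 are both planar so the ring-fusion stereochemistry of 7 is erased; strain release makes 8 a very reactive Michael acceptor, Me2CuLi/TMSCl delivers methyl to C10 from the convex face (anti to ring A, cis to H1), and Rubottom epoxidation of enol ether 9 can then only occur cis to that methyl (the other face would give a trans-fused bicyclo[3.2.0]heptane), forming the C6–O bond and fixing the cis-syn-cis skeleton; the closest known chemistry is cuprate addition to enones generated in situ from β-acyloxy ketones followed by Rubottom oxidation, but generation and trapping of a bicyclo[3.2.0]hept-1(5)-en-2-one has not been shown.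

**Step 6**
Reactants: 10 cis-syn-cis α-silyloxy ketone
Product: 13 C6,C8-dihydroxy ketone (C8-OH exo), via C7=C8 silyl enol ether 11 (not isolated), via bis-silyl ether 12 (not isolated)
Conditions: TMSOTf, Et3N, CH2Cl2, 0 °C; then DMDO, acetone, −40 °C; then citric acid, MeOH, 0 °C
Reagents that add atoms: dimethyldioxirane, CC1(C)OO1
Why: Soft enolisation can only go towards C8 (C6 is quaternary) and leaves the acetate alone, and Rubottom oxidation from the exo face of ring C (the concave face is shielded by ring A and its C4 methyl) sets C8 with oxygen cis to the C10 methyl; mild methanolysis removes both TMS groups but not the tertiary TES ether.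

**Step 7**
Reactants: 13 C6,C8-dihydroxy ketone
Product: 14 C8 tiglate of 13
Conditions: tigloyl chloride, pyridine, DMAP (cat.), CH2Cl2, 0 °C
Reagents that add atoms: (E)-2-methylbut-2-enoyl chloride, C/C=C(\C)C(Cl)=O
Why: DMAP-catalysed acylation takes the secondary C8 hydroxyl and leaves the hindered tertiary C6 hydroxyl free; the exo C8 ester is also the more stable epimer should the α-centre equilibrate.

**Step 8**
Reactants: 14 C8 tiglate of 13
Product: 15 C6 bromoacetate of 14
Conditions: BrCH2COBr, pyridine, CH2Cl2, −20 → 0 °C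
Reagents that add atoms: bromoacetyl bromide, BrCC(Br)=O
Why: O-acylation with a small, very reactive acyl bromide is the standard way to esterify a hindered tertiary alcohol and introduces C12 and C11 of the lactone; C4–OH is masked as its TES ether.

**Step 9**
Reactants: 15 C6 bromoacetate of 14
Product: 20 C4-O-triethylsilyl ether of the target, via phosphonium bromide 16 (not isolated), via ester ylide 17 (not isolated), via acetoxymethylated phosphonium bromide 18 (not isolated), via acetoxymethyl ylide 19 (not isolated)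
Conditions: PPh3, MeCN, rt; then Et3N, BrCH2OAc, 0 °C; then Et3N, toluene, 80 °C
Reagents that add atoms: bromomethyl acetate, CC(=O)OCBr
Why: Phosphonium salt formation, C-alkylation of the stabilised ylide with the reactive acetoxymethyl bromide at 0 °C (before the slower ring closure) and intramolecular Wittig olefination of the C7 ketone on heating close the butenolide with C13–OAc in place; the C7=C11 geometry is fixed by the ring.

**Step 10**
Reactants: 20 C4-O-triethylsilyl ether of the target
Product: 21 CNP0210373.1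
Conditions: HF·pyridine, THF, 0 °C → rt
Reagents that add atoms: none
Why: Fluoride-mediated cleavage of the tertiary silyl ether under mildly acidic conditions frees the C4 hydroxyl without touching the acetates, the tiglate or the butenolide.

## Compound list

1 | cyclopentane-1,3-dione | O=C1CCC(=O)C1 | starting material
2 | 3-oxocyclopent-1-en-1-yl acetate (3-acetoxycyclopent-2-enone) | CC(=O)OC1=CC(=O)CC1 | intermediate
3 | (1R,4S)-cis-4-acetoxycyclopent-2-en-1-ol | CC(=O)O[C@@H]1C=C[C@H](O)C1 | starting material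
4 | (4S)-4-acetoxycyclopent-2-en-1-one | CC(=O)O[C@@H]1C=CC(=O)C1 | intermediate
5 | bromomagnesium (1R,4S)-4-acetoxy-1-methylcyclopent-2-en-1-olate (methyl trans to OAc) | CC(=O)O[C@@H]1C=C[C@](C)(O[Mg]Br)C1 | intermediate
6 | (1S,4R)-4-methyl-4-(triethylsilyloxy)cyclopent-2-en-1-yl acetate (the two oxygens cis) | CC(=O)O[C@@H]1C=C[C@](C)(O[Si](CC)(CC)CC)C1 | intermediate
7 | tricyclic β-acetoxy ketone: C7=O, C10-OAc, C6-H; cyclobutane trans to C2-OAc and C4-OTES, cis to C4-Me; cis-anti-cis isomer drawn, cis-syn-cis epimer pair at C6/C10 also present | C1C[C@@]2(OC(C)=O)[C@@H]3[C@@H](OC(C)=O)C[C@@](C)(O[Si](CC)(CC)CC)[C@@H]3[C@H]2C1=O | intermediate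
8 | cyclobutene-fused enone (C6=C10, C7=O), ring A cis-fused at C1/C5 | C1CC2[C@@H]3[C@@H](OC(C)=O)C[C@@](C)(O[Si](CC)(CC)CC)[C@@H]3C=2C1=O | intermediate
9 | C7 trimethylsilyl enol ether (C6=C7), C10-Me cis to H1 | C1C[C@]2(C)[C@@H]3[C@@H](OC(C)=O)C[C@@](C)(O[Si](CC)(CC)CC)[C@@H]3C2=C1O[Si](C)(C)C | intermediate
10 | cis-syn-cis α-silyloxy ketone: C6-OTMS cis to C10-Me, H1 and H5; C7=O | C1C[C@]2(C)[C@@H]3[C@@H](OC(C)=O)C[C@@](C)(O[Si](CC)(CC)CC)[C@@H]3[C@]2(O[Si](C)(C)C)C1=O | intermediate
11 | C7=C8 trimethylsilyl enol ether of 10 | C1C[C@]2(C)[C@@H]3[C@@H](OC(C)=O)C[C@@](C)(O[Si](CC)(CC)CC)[C@@H]3[C@]2(O[Si](C)(C)C)C=1O[Si](C)(C)C | intermediate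
12 | C6,C8-bis(trimethylsilyloxy) C7 ketone (C8-O exo) | C[Si](C)(C)O[C@H]1C[C@]2(C)[C@@H]3[C@@H](OC(C)=O)C[C@@](C)(O[Si](CC)(CC)CC)[C@@H]3[C@]2(O[Si](C)(C)C)C1=O | intermediate
13 | C6,C8-dihydroxy C7 ketone (C8-OH exo, cis to C10-Me and C6-OH) | O[C@H]1C[C@]2(C)[C@@H]3[C@@H](OC(C)=O)C[C@@](C)(O[Si](CC)(CC)CC)[C@@H]3[C@]2(O)C1=O | intermediate
14 | C8 tiglate of 13 | C/C=C(\C)C(=O)O[C@H]1C[C@]2(C)[C@@H]3[C@@H](OC(C)=O)C[C@@](C)(O[Si](CC)(CC)CC)[C@@H]3[C@]2(O)C1=O | intermediate
15 | C6 bromoacetate of 14 | C/C=C(\C)C(=O)O[C@H]1C[C@]2(C)[C@@H]3[C@@H](OC(C)=O)C[C@@](C)(O[Si](CC)(CC)CC)[C@@H]3[C@]2(OC(=O)CBr)C1=O | intermediate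
16 | triphenylphosphonium bromide from 15 | C/C=C(\C)C(=O)O[C@H]1C[C@]2(C)[C@@H]3[C@@H](OC(C)=O)C[C@@](C)(O[Si](CC)(CC)CC)[C@@H]3[C@]2(OC(=O)C[P+](c4ccccc4)(c4ccccc4)c4ccccc4)C1=O.[Br-] | intermediate
17 | ester-stabilised ylide | C/C=C(\C)C(=O)O[C@H]1C[C@]2(C)[C@@H]3[C@@H](OC(C)=O)C[C@@](C)(O[Si](CC)(CC)CC)[C@@H]3[C@]2(OC(=O)C=P(c4ccccc4)(c4ccccc4)c4ccccc4)C1=O | intermediate
18 | C11-acetoxymethylated phosphonium bromide (both C11 epimers) | C/C=C(\C)C(=O)O[C@H]1C[C@]2(C)[C@@H]3[C@@H](OC(C)=O)C[C@@](C)(O[Si](CC)(CC)CC)[C@@H]3[C@]2(OC(=O)C(COC(C)=O)[P+](c4ccccc4)(c4ccccc4)c4ccccc4)C1=O.[Br-] | intermediate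
19 | acetoxymethyl-substituted ylide | C/C=C(\C)C(=O)O[C@H]1C[C@]2(C)[C@@H]3[C@@H](OC(C)=O)C[C@@](C)(O[Si](CC)(CC)CC)[C@@H]3[C@]2(OC(=O)C(COC(C)=O)=P(c4ccccc4)(c4ccccc4)c4ccccc4)C1=O | intermediate
20 | C4-O-triethylsilyl ether of the target | C/C=C(\C)C(=O)O[C@H]1C[C@]2(C)[C@@H]3[C@@H](OC(C)=O)C[C@@](C)(O[Si](CC)(CC)CC)[C@@H]3[C@@]23OC(=O)C(COC(C)=O)=C13 | intermediate
21 | CNP0210373.1 | C/C=C(\C)C(=O)O[C@H]1C[C@]2(C)[C@@H]3[C@@H](OC(C)=O)C[C@@](C)(O)[C@@H]3[C@@]23OC(=O)C(COC(C)=O)=C13 | target

## Step count and risks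

Total step count: 10. Longest linear sequence: 9 steps (3 → 21, steps 2–10); step 1 is a one-step side branch that joins at step 4.

The three steps most likely to fail:

**Step 5 (the proposed new relay).** The strained enone 8 may form too slowly, isomerise out of conjugation or oligomerise before the cuprate traps it. The fallback uses only known chemistry and sets out from 6. Commercial 3-methylcyclopentane-1,2-dione is O-silylated (TMSCl, Et3N) to 3-methyl-2-(trimethylsilyloxy)cyclopent-2-en-1-one F1. Irradiating F1 with 6 at 350 nm is an ordinary enone–alkene [2+2] photocycloaddition that brings in C6–O and C10–Me directly. It gives 10 together with its cis-anti-cis ring-fusion isomer F2, and 10 is separated by chromatography. The price is that the ring fusion is no longer controlled (F2 may dominate). The fallback comes back to the route at 10.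

**Step 9 (butenolide closure).** C-alkylation of ylide 17 must outrun its own ring closure, and the Wittig step has to build a tetrasubstituted alkene at a ketone whose concave face is blocked by the C4 methyl. The fallback sets out from 14 and also covers a failure of the acylation in step 8. Heating 14 with Meldrum's acid (toluene, 90 °C; acyl-ketene acylation, no acyl halide) gives the malonic half-ester F3. Intramolecular Knoevenagel condensation (TiCl4, pyridine, THF, 0 °C) gives the C11 carboxy butenolide F4. BH3·SMe2 reduces the free acid to the hydroxymethyl butenolide F5. Acetylation (Ac2O, pyridine) returns to the route at 20.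

**Step 6 (C8 oxygenation).** The exo face of ring C carries the C10 methyl and the C6 silyloxy group, so the oxidant may enter from the other face. In that case 10 gives the C8-epimeric diol F6. Mitsunobu esterification of the C8-epimeric diol F6 with tiglic acid (PPh3, DIAD, THF) forms the C8–O ester bond with inversion and comes back to the route at 14.

## Further compounds

F1 | step 5 | 3-methyl-2-(trimethylsilyloxy)cyclopent-2-en-1-one | CC1=C(O[Si](C)(C)C)C(=O)CC1
F2 | step 5 | cis-anti-cis isomer of 10 (C6 and C10 inverted) | C1C[C@@]2(C)[C@@H]3[C@@H](OC(C)=O)C[C@@](C)(O[Si](CC)(CC)CC)[C@@H]3[C@@]2(O[Si](C)(C)C)C1=O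
F3 | step 9 | C6 malonic half-ester of 14 | C/C=C(\C)C(=O)O[C@H]1C[C@]2(C)[C@@H]3[C@@H](OC(C)=O)C[C@@](C)(O[Si](CC)(CC)CC)[C@@H]3[C@]2(OC(=O)CC(O)=O)C1=O
F4 | step 9 | C11 carboxy butenolide | C/C=C(\C)C(=O)O[C@H]1C[C@]2(C)[C@@H]3[C@@H](OC(C)=O)C[C@@](C)(O[Si](CC)(CC)CC)[C@@H]3[C@@]23OC(=O)C(C(O)=O)=C13
F5 | step 9 | C11 hydroxymethyl butenolide | C/C=C(\C)C(=O)O[C@H]1C[C@]2(C)[C@@H]3[C@@H](OC(C)=O)C[C@@](C)(O[Si](CC)(CC)CC)[C@@H]3[C@@]23OC(=O)C(CO)=C13
F6 | step 6 | C8-epimer of 13 | O[C@@H]1C[C@]2(C)[C@@H]3[C@@H](OC(C)=O)C[C@@](C)(O[Si](CC)(CC)CC)[C@@H]3[C@]2(O)C1=O
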